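Watch the trapped intermediate. You asked me for a quick number on this flask, so I looked first at how much catalyst leaves its working round.

starting material 0.20 M; second substrate 0.200 M; capture agent 0.0100 M; free catalyst 4.0 mM

    starting material + free catalyst ⇌ catalyst intermediate A (K1 = 4.1 M⁻¹, k1 = 7400 M⁻¹ h⁻¹)
    catalyst intermediate A → free catalyst + target (k2 = 20 h⁻¹)
    second substrate + free catalyst ⇌ catalyst intermediate B (K3 = 3.8 M⁻¹, k3 = 110 M⁻¹ h⁻¹)
    catalyst intermediate B → free catalyst + second product (k4 = 900 h⁻¹)
    catalyst intermediate A + capture agent → trapped intermediate (k5 = 20 M⁻¹ h⁻¹)
    2 second substrate → self-condensation product (k6 = 0.26 M⁻¹ h⁻¹)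

* the form that holds most of the catalyst when 50% of the starting material are converted (trapped intermediate / free catalyst / catalyst intermediate B / catalyst intermediate A)
* its share of the catalyst then

I counted lifetimes. In this flask, catalyst sitting as intermediate A lasted 3.00 min before it gave target, but 5.00 h before the capture agent took it, so turnover came much sooner. From these two lifetimes I took one number:

passes per capture = 5.00 h / 3.00 min = 100

These passes per capture are the target made, on average, for each catalyst lost at the charged capture agent.

At 50% conversion, 0.100 M of starting material had gone, and I counted that as target:

trapped = 0.100 M / 100 = 1.00 mM, or 25.0% of the catalyst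

So about a quarter had left the round. Intermediate A falls back at 1800 h⁻¹, faster than it turns over, so I held it in equilibrium with free catalyst:

c(intermediate A) / c(free catalyst) = 0.410

Intermediate B, at 0.0244 of free catalyst even at the charged second substrate, I dropped. That left:

free catalyst = (1 − 25.0%) / (1 + 0.410) = 53.2%

I committed to free catalyst at 53.2%, more than the trapped share.

The forecast named free catalyst at 54%, a little above my figure, with capture that “locks up a little under 1 mM of the 4 mM catalyst”.

The flask reached that conversion at 3.88 h and gave free catalyst at 54.2%, more than the trapped intermediate at 23.4% or intermediate A at 22.0%, so free catalyst was the resting state. Target was then forming at 0.0176 M h⁻¹. At 10.0 h the flask held target at 82.1% of the starting material charged, and dividing that by 100 passes per capture gave 41.1% of the catalyst trapped. The flask showed 37.9% trapped, with capture agent at 84.9% of its charge.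

(The numbers are those of an exercise; the run is a simulation.)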